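**Retrosynthetic overview**
1. Target 14 comes from the bis-benzyl ether 13 by O-debenzylation as the last step. Cutting the ester C–O bond of 13 gives alcohol 11 and stearoyl chloride 12.
2. Alcohol 11 comes from the saturated ester 9 by ester reduction. Ester 9 comes from the cinnamate 8 by C=C saturation, and 8 from the cinnamic acid 7.
3. Key C–C disconnection: the Cα=Cβ bond of 7 leads back to aldehyde 4 and malonic acid 5 (Knoevenagel–Doebner aldol-type condensation with loss of CO2).
4. Aldehyde 4 comes from 5-hydroxyvanillin 3, which comes from 5-bromovanillin 2 and then vanillin 1.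
5. No ring is formed. The single benzene ring is bought in with vanillin.

Assumption: the target SMILES holds no stereocentre, so the compound is achiral and there is no enantiomer to select. The acyl chain is read as octadecanoyl (C18), and the only stereo-element on the way is the E alkene of 7 and 8, which step 6 erases.

**Step 1**
Reactants: 1 vanillin (4-hydroxy-3-methoxybenzaldehyde)
Product: 2 5-bromovanillin (3-bromo-4-hydroxy-5-methoxybenzaldehyde)
Conditions: Br2 (1.05 equiv), AcOH, rt, 2 h; then ice-water, filter
Reagents that add atoms: bromine, BrBr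
Why: Electrophilic aromatic bromination in which the free phenol directs to its only open ortho position (C5), the para position being blocked by the formyl group, so a single monobromide precipitates.

**Step 2**
Reactants: 2 5-bromovanillin
Product: 3 5-hydroxyvanillin (3,4-dihydroxy-5-methoxybenzaldehyde)
Conditions: NaOH (7 equiv), Cu powder (5 mol%), H2O, reflux, N2, 24 h; then HCl to pH 2, EtOAc extraction
Reagents that add atoms: sodium hydroxide, [Na+].[OH-]
Why: Copper-catalysed Ullmann-type hydroxylation of the aryl bromide, in which the para-phenolate makes the aldehyde a vinylogous carboxylate and so shields it from Cannizzaro disproportionation in the hot alkali.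

**Step 3**
Reactants: 3 5-hydroxyvanillin
Product: 4 3,4-bis(benzyloxy)-5-methoxybenzaldehyde
Conditions: BnBr (2.4 equiv), K2CO3 (3 equiv), DMF, 60 °C, N2
Reagents that add atoms: benzyl bromide, BrCc1ccccc1
Why: Double Williamson ether synthesis on the two acidic phenols gives benzyl ethers that withstand amine base, hydride and acylation and can be removed at the end under neutral conditions.

**Step 4**
Reactants: 4 3,4-bis(benzyloxy)-5-methoxybenzaldehyde; 5 malonic acid
Product: 7 (E)-3-[3,4-bis(benzyloxy)-5-methoxyphenyl]prop-2-enoic acid, via arylidenemalonic acid 6 (not isolated)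
Conditions: malonic acid (2 equiv), piperidine (0.1 equiv), pyridine, 95 °C, 4 h; then cold 2 M HCl, filter
Reagents that add atoms: malonic acid (compound 5), OC(=O)CC(=O)O
Why: Knoevenagel–Doebner condensation, the malonate version of the aldol condensation, in which the malonic acid enolate adds to the piperidine-activated aldehyde to forge the new C–C bond, dehydration gives 6, and decarboxylation in hot pyridine delivers the thermodynamically favoured E acid without creating a stereocentre.

**Step 5**
Reactants: 7 (E)-3-[3,4-bis(benzyloxy)-5-methoxyphenyl]prop-2-enoic acid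
Product: 8 methyl (E)-3-[3,4-bis(benzyloxy)-5-methoxyphenyl]prop-2-enoate
Conditions: MeI (1.5 equiv), K2CO3 (1.5 equiv), DMF, rt
Reagents that add atoms: iodomethane, CI
Why: SN2 O-alkylation of the potassium carboxylate runs at room temperature without acid, so the benzyl ethers and the E alkene stay untouched.

**Step 6**
Reactants: 8 methyl (E)-3-[3,4-bis(benzyloxy)-5-methoxyphenyl]prop-2-enoate
Product: 9 methyl 3-[3,4-bis(benzyloxy)-5-methoxyphenyl]propanoate
Conditions: NaBH4 (4 equiv), NiCl2·6H2O (0.2 equiv), MeOH/THF (3:1), 0 °C to rt; filter through Celite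
Reagents that add atoms: none
Why: Conjugate reduction with nickel boride (Ni2B) formed in situ from NiCl2 and NaBH4 saturates the electron-poor cinnamate C=C at 0 °C without hydrogenolysing aryl benzyl ethers or reducing the ester, and no stereocentre arises.

**Step 7**
Reactants: 9 methyl 3-[3,4-bis(benzyloxy)-5-methoxyphenyl]propanoate
Product: 11 3-[3,4-bis(benzyloxy)-5-methoxyphenyl]propan-1-ol, via arylpropanal 10 (not isolated)
Conditions: LiAlH4 (1.2 equiv), THF, 0 °C to rt; then H2O, 15% NaOH, H2O
Reagents that add atoms: none
Why: Hydride reduction of the ester with LiAlH4 passes through the aldehyde 10, which is reduced faster than the ester, while aryl ethers are inert to hydride.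

**Step 8**
Reactants: 11 3-[3,4-bis(benzyloxy)-5-methoxyphenyl]propan-1-ol; 12 stearoyl chloride (octadecanoyl chloride)
Product: 13 3-[3,4-bis(benzyloxy)-5-methoxyphenyl]propyl octadecanoate
Conditions: Et3N (1.5 equiv), DMAP (0.1 equiv), CH2Cl2, 0 °C to rt
Reagents that add atoms: stearoyl chloride (compound 12), CCCCCCCCCCCCCCCCCC(=O)Cl
Why: DMAP-catalysed nucleophilic acyl substitution on an unhindered primary alcohol is fast and unambiguous because both phenols are masked, so only one hydroxyl can be acylated.

**Step 9**
Reactants: 13 3-[3,4-bis(benzyloxy)-5-methoxyphenyl]propyl octadecanoate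
Product: 14 3-(3,4-dihydroxy-5-methoxyphenyl)propyl octadecanoate (target)
Conditions: H2 (1 atm), 10% Pd/C, THF/EtOH (1:1), rt; filter through Celite under N2
Reagents that add atoms: none
Why: Catalytic hydrogenolysis over Pd/C cleaves the two aryl benzyl ethers under neutral conditions, while the 3-arylpropyl ester C–O bond is neither benzylic nor allylic and therefore survives.

**Compound list**
1 | vanillin (4-hydroxy-3-methoxybenzaldehyde) | COc1cc(C=O)ccc1O | starting material
2 | 5-bromovanillin (3-bromo-4-hydroxy-5-methoxybenzaldehyde) | COc1cc(C=O)cc(Br)c1O | intermediate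
3 | 5-hydroxyvanillin (3,4-dihydroxy-5-methoxybenzaldehyde) | COc1cc(C=O)cc(O)c1O | intermediate
4 | 3,4-bis(benzyloxy)-5-methoxybenzaldehyde | COc1cc(C=O)cc(OCc2ccccc2)c1OCc1ccccc1 | intermediate
5 | malonic acid | OC(=O)CC(=O)O | starting material
6 | 2-[3,4-bis(benzyloxy)-5-methoxybenzylidene]malonic acid | COc1cc(C=C(C(=O)O)C(=O)O)cc(OCc2ccccc2)c1OCc1ccccc1 | intermediate (not isolated)
7 | (E)-3-[3,4-bis(benzyloxy)-5-methoxyphenyl]prop-2-enoic acid | COc1cc(/C=C/C(=O)O)cc(OCc2ccccc2)c1OCc1ccccc1 | intermediate
8 | methyl (E)-3-[3,4-bis(benzyloxy)-5-methoxyphenyl]prop-2-enoate | COc1cc(/C=C/C(=O)OC)cc(OCc2ccccc2)c1OCc1ccccc1 | intermediate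
9 | methyl 3-[3,4-bis(benzyloxy)-5-methoxyphenyl]propanoate | COc1cc(CCC(=O)OC)cc(OCc2ccccc2)c1OCc1ccccc1 | intermediate
10 | 3-[3,4-bis(benzyloxy)-5-methoxyphenyl]propanal | COc1cc(CCC=O)cc(OCc2ccccc2)c1OCc1ccccc1 | intermediate (not isolated)
11 | 3-[3,4-bis(benzyloxy)-5-methoxyphenyl]propan-1-ol | COc1cc(CCCO)cc(OCc2ccccc2)c1OCc1ccccc1 | intermediate
12 | stearoyl chloride (octadecanoyl chloride) | CCCCCCCCCCCCCCCCCC(=O)Cl | starting material
13 | 3-[3,4-bis(benzyloxy)-5-methoxyphenyl]propyl octadecanoate | CCCCCCCCCCCCCCCCCC(=O)OCCCc1cc(OCc2ccccc2)c(OCc2ccccc2)c(OC)c1 | intermediate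
14 | 3-(3,4-dihydroxy-5-methoxyphenyl)propyl octadecanoate (achiral) | CCCCCCCCCCCCCCCCCC(=O)OCCCc1cc(O)c(O)c(OC)c1 | target

**Total step count:** 9
**Longest linear sequence:** 9 steps (1 to 14)

**Three steps most likely to fail**

Step 2 (hydroxylation of 2). A day in boiling alkali invites hydrodebromination back to vanillin and oxidative tarring of the catecholate, so the yield is moderate and purification can be tedious. The fallback sets out from 2 and comes back to the route at 4, bypassing 3. It replaces hydrolysis of the free phenolate by C–B bond formation and oxidation on a protected substrate. The phenol of 2 is benzylated (BnBr, K2CO3, DMF) to 4-(benzyloxy)-3-bromo-5-methoxybenzaldehyde F1. Miyaura borylation (B2pin2, Pd(dppf)Cl2, KOAc, dioxane, 90 °C) gives 4-(benzyloxy)-3-methoxy-5-(4,4,5,5-tetramethyl-1,3,2-dioxaborolan-2-yl)benzaldehyde F2. Mild oxidation with NaBO3·4H2O in THF/H2O at rt gives 4-(benzyloxy)-3-hydroxy-5-methoxybenzaldehyde F3. A second benzylation (BnBr, K2CO3, DMF) converts F3 into 4.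

Step 6 (saturation of the alkene beside two aryl benzyl ethers). An over-active batch of nickel boride may clip a benzyl ether, and a sluggish one may leave alkene behind. Either way the mixture is hard to separate. The fallback sets out from 4 and comes back at 11. It removes the metal-surface reduction altogether by making the alkene doubly activated, so that plain hydride adds to it. Knoevenagel condensation of 4 with Meldrum's acid (cat. piperidinium acetate, EtOH, rt) gives 5-[3,4-bis(benzyloxy)-5-methoxybenzylidene]-2,2-dimethyl-1,3-dioxane-4,6-dione F4. NaBH4 (EtOH/CH2Cl2, 0 °C) adds hydride in 1,4 fashion to give 5-[3,4-bis(benzyloxy)-5-methoxybenzyl]-2,2-dimethyl-1,3-dioxane-4,6-dione F5. Heating in DMF/H2O (10:1) at 105 °C brings about hydrolytic ring opening and decarboxylation to 3-[3,4-bis(benzyloxy)-5-methoxyphenyl]propanoic acid F6. LiAlH4 in THF reduces F6 to 11.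

Step 9 (final double debenzylation). The waxy, lipophilic substrate can react sluggishly and leave mono-benzyl ethers, and the free catechol ester is air-sensitive if it must be chromatographed away from them. The fallback sets out from 11 and comes back at 14. It moves the deprotection ahead of the acylation and relies on enzymatic chemoselectivity. Hydrogenolysis of the small polar alcohol 11 (H2, 10% Pd/C, EtOH, rt) gives 3-(3,4-dihydroxy-5-methoxyphenyl)propan-1-ol F7. Immobilised Candida antarctica lipase B with vinyl stearate in tert-butyl methyl ether at 45 °C then acylates only the primary aliphatic hydroxyl and leaves both phenols free. This gives 14 after simple filtration of the enzyme.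

**Further compounds**
F1 | step 2 | 4-(benzyloxy)-3-bromo-5-methoxybenzaldehyde | COc1cc(C=O)cc(Br)c1OCc1ccccc1
F2 | step 2 | 4-(benzyloxy)-3-methoxy-5-(4,4,5,5-tetramethyl-1,3,2-dioxaborolan-2-yl)benzaldehyde | COc1cc(C=O)cc(B2OC(C)(C)C(C)(C)O2)c1OCc1ccccc1
F3 | step 2 | 4-(benzyloxy)-3-hydroxy-5-methoxybenzaldehyde | COc1cc(C=O)cc(O)c1OCc1ccccc1
F4 | step 6 | 5-[3,4-bis(benzyloxy)-5-methoxybenzylidene]-2,2-dimethyl-1,3-dioxane-4,6-dione | COc1cc(C=C2C(=O)OC(C)(C)OC2=O)cc(OCc2ccccc2)c1OCc1ccccc1
F5 | step 6 | 5-[3,4-bis(benzyloxy)-5-methoxybenzyl]-2,2-dimethyl-1,3-dioxane-4,6-dione | COc1cc(CC2C(=O)OC(C)(C)OC2=O)cc(OCc2ccccc2)c1OCc1ccccc1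
F6 | step 6 | 3-[3,4-bis(benzyloxy)-5-methoxyphenyl]propanoic acid | COc1cc(CCC(=O)O)cc(OCc2ccccc2)c1OCc1ccccc1
F7 | step 9 | 3-(3,4-dihydroxy-5-methoxyphenyl)propan-1-ol | COc1cc(CCCO)cc(O)c1O
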